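**Retrosynthetic overview**

1. The target is taken back to diene-diol 24 by removing the C10–C11 oxirane (Shi epoxidation, last ring formed) and the two tiglates at C2–O and C8–O (double Yamaguchi esterification).
2. The strategy rests on the cyclohexanone ring C1–C6: C1 (side-chain carbon) is β and C6 (acetate carbon) is α to the C5 ketone, and the C2 oxygen is cis to the C1 side chain and to the C3–C4 oxirane. A C6=C1 enone with a free C2 hydroxyl (7) can therefore accept the C7 alkenyl group at C1 under direction from C2–O and take the acetate at C6 in the same operation (C1–C7 and C6–O; no ring closed).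
3. Enone 7 comes from toluquinone. The carbocycle is bought; cyclopentadiene masks the unsubstituted alkene so that the C3–C4 oxirane (first ring formed) goes onto the methylated alkene, then retro-Diels–Alder, Luche reduction at C2 and lipase resolution follow.
4. The alkenyl donor comes from vinyl bromide 16, made from 4-methylpent-3-enoic acid via a silyl ynone whose asymmetric transfer hydrogenation sets C8, then O-silylation and Markovnikov bromoboration of the terminal alkyne.

Key step: step 11

Numbering used throughout: ring C1 (side chain), C2 (O-tigloyl), C3/C4 (oxirane, methyl on C4), C5 (ketone), C6 (acetate); chain C7(=C14H2)–C8–C9–C10=C11(Me)2.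

Assumption: the lipase in step 5 is taken to acetylate the (5R)-carbinol (oxirane carbon as the larger flank), leaving 7 as the alcohol; if the sense were reversed, the acetate would be the wanted antipode and would be deacetylated with the same lipase in methanol.

**Fragment A: enone 7**

Step 1
Reactants: 1 2-methyl-1,4-benzoquinone; 2 cyclopenta-1,3-diene (freshly cracked)
Product: 3 racemic endo cis-fused adduct 2-methyl-4a,5,8,8a-tetrahydro-5,8-methanonaphthalene-1,4-dione
Conditions: CH2Cl2, 0 °C → rt
Reagents that add atoms: none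
Why: Diels–Alder reaction; the diene should add to the unsubstituted, more reactive quinone alkene with endo selectivity, leaving the methylated ene-dione alkene free.

Step 2
Reactants: 3 racemic endo adduct
Product: 4 racemic 2,3-epoxide of 3 with the oxirane on the convex face (cis to the ring-fusion hydrogens)
Conditions: 30% H2O2, Na2CO3, acetone–H2O, 0 °C
Reagents that add atoms: hydrogen peroxide, OO
Why: Weitz–Scheffer nucleophilic epoxidation; hydroperoxide attacks only the electron-poor ene-dione alkene from the open convex face of the cage, so the oxirane carbons C3 and C4 are set cis to each other by ring constraint.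

Step 3
Reactants: 4 racemic tricyclic epoxy-dione
Product: 5 racemic 2,3-epoxy-2-methylcyclohex-5-ene-1,4-dione (1-methyl-7-oxabicyclo[4.1.0]hept-3-ene-2,5-dione)
Conditions: flash vacuum pyrolysis, ca. 500 °C, 0.05 mmHg; cyclopentadiene collected in a separate liquid-N2 trap
Reagents that add atoms: none
Why: retro-Diels–Alder cycloreversion expels cyclopentadiene and restores the C6=C1 alkene without touching the oxirane stereocentres.

Step 4
Reactants: 5 racemic epoxyquinone
Product: 6 racemic syn-epoxyquinol (1S*,5S*,6S*)-5-hydroxy-1-methyl-7-oxabicyclo[4.1.0]hept-3-en-2-one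
Conditions: NaBH4, CeCl3·7H2O, MeOH, −78 °C
Reagents that add atoms: none
Why: Luche reduction; 1,2-hydride delivery should go to the C2 carbonyl (next to the oxirane CH) rather than to C5 (next to the methylated C4), and anti to the oxirane oxygen, which places the new C2 hydroxyl syn to the oxirane.

Step 5
Reactants: 6 racemic syn-epoxyquinol
Product: 7 (1S,5S,6S)-5-hydroxy-1-methyl-7-oxabicyclo[4.1.0]hept-3-en-2-one
Conditions: Amano lipase PS, vinyl acetate, MTBE, 30 °C, run to just past half conversion; chromatography
Reagents that add atoms: none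
Why: lipase-catalysed kinetic resolution by irreversible transesterification; the enzyme should acetylate the (5R)-antipode and leave the (1S,5S,6S)-alcohol, so no stereocentre is formed but the unwanted antipode is removed as its acetate.

**Fragment B: vinyl bromide 16**

Step 6
Reactants: 8 4-methylpent-3-enoic acid
Product: 10 N-methoxy-N,4-dimethylpent-3-enamide, via acyl imidazolide 9 (not isolated)
Conditions: CDI, CH2Cl2, rt; then MeNH(OMe)·HCl, rt
Reagents that add atoms: N,O-dimethylhydroxylamine hydrochloride, CNOC.Cl
Why: amide coupling through the acyl imidazolide gives the Weinreb amide under neutral conditions that should not move the β,γ-alkene into conjugation.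

Step 7
Reactants: 10 Weinreb amide
Product: 11 6-methyl-1-(trimethylsilyl)hept-5-en-1-yn-3-one
Conditions: TMS-acetylene, n-BuLi, THF, −78 °C; then 10, −78 → −20 °C; inverse quench into cold aq NH4Cl
Reagents that add atoms: ethynyltrimethylsilane, C#C[Si](C)(C)C
Why: Weinreb ketone synthesis; the chelated tetrahedral adduct of the lithium acetylide survives until work-up, so the ynone forms without over-addition.

Step 8
Reactants: 11 silyl ynone
Product: 12 (S)-6-methyl-1-(trimethylsilyl)hept-5-en-1-yn-3-ol
Conditions: Ru[(S,S)-TsDPEN](p-cymene) (cat.), i-PrOH, rt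
Reagents that add atoms: none
Why: Noyori asymmetric transfer hydrogenation under base-free conditions; with the alkynyl group in the role that aryl plays for aryl ketones, the (S,S)-ligand should deliver hydride to the face that gives the (S)-carbinol (C8).

Step 9
Reactants: 12 (S)-propargylic alcohol
Product: 14 (S)-3-(tert-butyldimethylsilyloxy)-6-methylhept-5-en-1-yne, via bis-silyl compound 13 (not isolated)
Conditions: TBSCl, imidazole, DMF, rt; then MeOH, K2CO3, rt
Reagents that add atoms: tert-butyldimethylsilyl chloride, CC(C)(C)[Si](C)(C)Cl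
Why: O-silylation followed in the same pot by methanolysis of the alkynyl C–Si bond, which is far more labile to carbonate/methanol than the O–TBS ether; C8 is not involved.

Step 10
Reactants: 14 terminal alkyne
Product: 16 (S)-2-bromo-3-(tert-butyldimethylsilyloxy)-6-methylhepta-1,5-diene, via bromoalkenylborane 15 (not isolated)
Conditions: B-Br-9-BBN (1.1 equiv), CH2Cl2, 0 °C; then AcOH, 0 °C; aq NaHCO3
Reagents that add atoms: B-bromo-9-borabicyclo[3.3.1]nonane, BrB1C2CCCC1CCC2
Why: haloboration–protodeboronation; B–Br adds syn to the terminal alkyne with bromine at the internal carbon (Markovnikov) and acetic acid replaces boron by hydrogen, while the trisubstituted alkene and the silyl ether should not react with the near-stoichiometric borane at 0 °C.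

**Key step and endgame**

Step 11
Reactants: 7 (1S,5S,6S)-enone; 16 vinyl bromide
Product: 23 (1R,2S,3S,4S,6S,8S)-6-acetoxy-3,4-epoxy-2-hydroxy-4-methyl-1-[3-(tert-butyldimethylsilyloxy)-6-methylhepta-1,5-dien-2-yl]cyclohexan-5-one, via alkenyllithium 17 (not isolated), via alkenylmagnesium bromide 18 (not isolated), via magnesium alkoxide 19 (not isolated), via magnesium enolate 20 (not isolated), via bis(trimethylsilyl) enol ether 21 (not isolated), via C2 trimethylsilyl ether 22 (not isolated)
Conditions: (a) 16, t-BuLi (2 equiv), Et2O, −78 °C; MgBr2·OEt2, −78 °C; (b) 7, i-PrMgCl (1.0 equiv, slow addition), THF, −78 °C; add (a), −78 → −30 °C; TMSCl, Et3N, DMPU, −78 → 0 °C; cold aq NaHCO3/pentane wash, concentrate; (c) Pb(OAc)4, CH2Cl2, −20 °C; (d) 10% aq citric acid, THF, 0 °C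
Reagents that add atoms: lead tetraacetate, CC(=O)O[Pb](OC(C)=O)(OC(C)=O)OC(C)=O
Why: i-PrMgCl turns the C2 hydroxyl of 7 into magnesium alkoxide 19, which takes up 18 as an alkoxy(alkenyl)magnesium species and hands the C7 alkenyl group to the adjacent β-carbon C1 through a cyclic transition state, giving enolate 20. The closest known reaction type is the alkoxide-directed syn conjugate addition of Grignard reagents to 4-hydroxycyclohex-2-enones, joined here to enolate silylation and lead tetraacetate α-acetoxylation of the silyl enol ether (Rubottom-type oxidation). No ring is closed; the bonds C1–C7 and C6–O are formed. C1 is set by the C2 alkoxide, which delivers the alkenyl group on its own, oxirane-bearing face and must thereby override both 1,2-attack at C5 (already hindered by the fully substituted C4) and the usual anti addition. C6 is set by the new C1 substituent, which screens its own face of enol ether 21 so that acetate is transferred from lead on the opposite face, trans to C1. The enolate can form only toward C6 because C4 is fully substituted, TMSCl caps both the enolate and the C2 alkoxide so that C2 returns as the free hydroxyl after the citric acid wash, and magnesium halides and Et3N are washed out before oxidation because they would consume Pb(OAc)4.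

Step 12
Reactants: 23 silyl ether
Product: 24 (1R,2S,3S,4S,6S,8S)-6-acetoxy-3,4-epoxy-2-hydroxy-1-(3-hydroxy-6-methylhepta-1,5-dien-2-yl)-4-methylcyclohexan-5-one
Conditions: HF·pyridine, pyridine, THF, 0 °C → rt
Reagents that add atoms: none
Why: fluoride-mediated desilylation under pyridine buffering should cleave the allylic C8 silyl ether without opening the oxirane or disturbing the α-acetoxy ketone; no stereocentre changes.

Step 13
Reactants: 24 diol; 25 tiglic acid (two equivalents are incorporated, one at C2–O and one at C8–O)
Product: 27 (1R,2S,3S,4S,6S,8S)-2,8-bis-tiglate of 24, via mixed anhydride 26 (not isolated)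
Conditions: 25 (3 equiv), 2,4,6-trichlorobenzoyl chloride (3 equiv), Et3N (4 equiv), toluene, rt; then 24, DMAP (3 equiv), toluene, rt → 40 °C
Reagents that add atoms: tiglic acid (the second incorporated equivalent of 25), C/C=C(\C)C(=O)O
Why: Yamaguchi esterification with an excess of the preformed mixed anhydride; the tigloyl group passes through the acyl-DMAP cation to both secondary hydroxyls with retention at C2 and C8, and the (E)-ester, being the more stable isomer, should keep its geometry.

Step 14
Reactants: 27 bis-tiglate
Product: 28 target CNP0407453.3, the (10R)-10,11-epoxide of 27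
Conditions: D-fructose-derived Shi ketone (30 mol %), Oxone (2KHSO5·KHSO4·K2SO4), K2CO3, Bu4NHSO4, Na2B4O7 buffer, MeCN–DMM–H2O, 0 °C
Reagents that add atoms: potassium peroxymonosulfate, [K+].[O-]S(=O)(=O)OO
Why: Shi asymmetric epoxidation; the chiral dioxirane reacts through a spiro transition state with the electron-rich trisubstituted C10=C11 alkene and should give the (10R)-oxirane, while the hindered 1,1-disubstituted C7=C14 alkene and the electron-poor tiglates are left.

**Compound list**

1 | 2-methyl-1,4-benzoquinone | CC1=CC(=O)C=CC1=O | starting material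
2 | cyclopenta-1,3-diene | C1=CCC=C1 | starting material
3 | racemic endo cis-fused Diels–Alder adduct (the antipode that leads to 7 is drawn) | CC1=CC(=O)[C@@H]2[C@@H]3C=C[C@@H](C3)[C@@H]2C1=O | intermediate
4 | racemic convex-face 2,3-epoxide of 3 (the antipode that leads to 7 is drawn) | C[C@@]12O[C@H]2C(=O)[C@@H]2[C@@H]3C=C[C@@H](C3)[C@@H]2C1=O | intermediate
5 | racemic 1-methyl-7-oxabicyclo[4.1.0]hept-3-ene-2,5-dione (the antipode that leads to 7 is drawn) | C[C@@]12O[C@H]2C(=O)C=CC1=O | intermediate
6 | racemic (1S*,5S*,6S*)-5-hydroxy-1-methyl-7-oxabicyclo[4.1.0]hept-3-en-2-one (one antipode drawn) | C1=C[C@H](O)[C@@H]2O[C@]2(C)C1=O | intermediate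
7 | (1S,5S,6S)-5-hydroxy-1-methyl-7-oxabicyclo[4.1.0]hept-3-en-2-one | C1=C[C@H](O)[C@@H]2O[C@]2(C)C1=O | intermediate
8 | 4-methylpent-3-enoic acid | CC(C)=CCC(=O)O | starting material
9 | 1-(4-methylpent-3-enoyl)imidazole | CC(C)=CCC(=O)n1ccnc1 | intermediate
10 | N-methoxy-N,4-dimethylpent-3-enamide | CC(C)=CCC(=O)N(C)OC | intermediate
11 | 6-methyl-1-(trimethylsilyl)hept-5-en-1-yn-3-one | CC(C)=CCC(=O)C#C[Si](C)(C)C | intermediate
12 | (S)-6-methyl-1-(trimethylsilyl)hept-5-en-1-yn-3-ol | C[Si](C)(C)C#C[C@H](CC=C(C)C)O | intermediate
13 | (S)-3-(tert-butyldimethylsilyloxy)-6-methyl-1-(trimethylsilyl)hept-5-en-1-yne | C[Si](C)(C)C#C[C@H](CC=C(C)C)O[Si](C)(C)C(C)(C)C | intermediate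
14 | (S)-3-(tert-butyldimethylsilyloxy)-6-methylhept-5-en-1-yne | C#C[C@H](CC=C(C)C)O[Si](C)(C)C(C)(C)C | intermediate
15 | B-[(1Z,3S)-2-bromo-3-(tert-butyldimethylsilyloxy)-6-methylhepta-1,5-dien-1-yl]-9-borabicyclo[3.3.1]nonane | Br/C(=C\B1C2CCCC1CCC2)[C@H](CC=C(C)C)O[Si](C)(C)C(C)(C)C | intermediate
16 | (S)-2-bromo-3-(tert-butyldimethylsilyloxy)-6-methylhepta-1,5-diene | C=C(Br)[C@H](CC=C(C)C)O[Si](C)(C)C(C)(C)C | intermediate
17 | alkenyllithium from 16 (Li at C7) | C=C([Li])[C@H](CC=C(C)C)O[Si](C)(C)C(C)(C)C | intermediate
18 | alkenylmagnesium bromide (MgBr at C7, C8 silyl ether) | C=C([Mg]Br)[C@H](CC=C(C)C)O[Si](C)(C)C(C)(C)C | intermediate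
19 | chloromagnesium C2-alkoxide of 7 | C1=C[C@H](O[Mg]Cl)[C@@H]2O[C@]2(C)C1=O | intermediate
20 | C5–C6 magnesium enolate of the conjugate adduct (C2 chloromagnesium alkoxide) | C=C([C@@H]1[C@H](O[Mg]Cl)[C@@H]2O[C@]2(C)C(O[Mg]Br)=C1)[C@H](CC=C(C)C)O[Si](C)(C)C(C)(C)C | intermediate
21 | C5-trimethylsilyl enol ether, C2 trimethylsilyl ether of the conjugate adduct | C=C([C@@H]1[C@H](O[Si](C)(C)C)[C@@H]2O[C@]2(C)C(O[Si](C)(C)C)=C1)[C@H](CC=C(C)C)O[Si](C)(C)C(C)(C)C | intermediate
22 | C6-acetoxy ketone with C2 trimethylsilyl ether and C8 TBS ether | C=C([C@@H]1[C@H](O[Si](C)(C)C)[C@@H]2O[C@]2(C)C(=O)[C@H]1OC(C)=O)[C@H](CC=C(C)C)O[Si](C)(C)C(C)(C)C | intermediate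
23 | (1R,2S,3S,4S,6S,8S)-ring ketone: C6 acetate, free C2 hydroxyl, C3–C4 oxirane, C8 TBS ether | C=C([C@@H]1[C@H](O)[C@@H]2O[C@]2(C)C(=O)[C@H]1OC(C)=O)[C@H](CC=C(C)C)O[Si](C)(C)C(C)(C)C | intermediate
24 | (1R,2S,3S,4S,6S,8S)-C2,C8-diol with C6 acetate | C=C([C@@H]1[C@H](O)[C@@H]2O[C@]2(C)C(=O)[C@H]1OC(C)=O)[C@H](CC=C(C)C)O | intermediate
25 | tiglic acid, (E)-2-methylbut-2-enoic acid | C/C=C(\C)C(=O)O | starting material
26 | tiglic 2,4,6-trichlorobenzoic anhydride | C/C=C(\C)C(=O)OC(=O)c1c(Cl)cc(Cl)cc1Cl | intermediate
27 | (1R,2S,3S,4S,6S,8S)-C2,C8-bis-tiglate with C10=C11 alkene | C=C([C@@H]1[C@H](OC(=O)/C(C)=C/C)[C@@H]2O[C@]2(C)C(=O)[C@H]1OC(C)=O)[C@H](CC=C(C)C)OC(=O)/C(C)=C/C | intermediate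
28 | CNP0407453.3, (1R,2S,3S,4S,6S,8S,10R) | C=C([C@@H]1[C@H](OC(=O)/C(C)=C/C)[C@@H]2O[C@]2(C)C(=O)[C@H]1OC(C)=O)[C@H](C[C@H]1OC1(C)C)OC(=O)/C(C)=C/C | target

**Step count**

Total: 14 steps. Longest linear sequence: 9 steps (steps 6–10, then 11–14; the enone arm, steps 1–5 then 11–14, is equally long).

**Steps most likely to fail**

Step 11. The alkenylmagnesium reagent may attack C5 directly, may be delivered to C1 on the face anti to the C2 oxygen, or the telescoped silylation/acetoxylation may degrade the oxirane-bearing enol ether. The fallback replaces magnesium-alkoxide direction by a rhodium-catalysed boronate addition and separates the C–C bond formation from the oxidation. Setting out from 16, Br/Li exchange (t-BuLi, −78 °C) and trapping with 2-isopropoxy-4,4,5,5-tetramethyl-1,3,2-dioxaborolane gives the alkenyl pinacolboronate F1. Rhodium-catalysed 1,4-addition (Hayashi–Miyaura reaction) of F1 to 7 with [Rh(OH)(cod)]2 and KOH in dioxane–H2O, in which the free C2 hydroxyl is expected to bind rhodium and bring the alkenyl group in syn to itself (a chiral bisphosphine such as BINAP of the matching sense can be added to reinforce this face), should give the β-alkenyl ketone F2. Treatment with LiN(SiMe3)2 (2.2 equiv) and TMSCl, which can enolise only toward C6, then gives the bis-silyl enol ether 21. Acetoxylation with Pb(OAc)4 and hydrolysis as in step 11 return to 23.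

Step 4. Hydride may attack the C5 carbonyl, may come in on the oxirane face, or may reduce both carbonyls. The fallback uses cage control followed by inversion. Setting out from 4, NaBH4 reduction on the intact tricycle (convex-face attack at the less hindered C2 carbonyl) should give the racemic endo hydroxy ketone F3. Flash vacuum pyrolysis then gives the racemic anti-epoxyquinol F4, and Mitsunobu reaction with 4-nitrobenzoic acid (PPh3, DIAD) inverts C2 to the syn 4-nitrobenzoate F5. Methanolysis with K2CO3 in MeOH returns to 6.

Step 14. The carbonate-buffered medium may hydrolyse or epimerise the C6 α-acetoxy ketone, oxygen transfer to the hindered substrate may be slow, or facial control at C10=C11 may be weak. The fallback is peracid epoxidation without reagent control, followed by separation. Setting out from 27, m-CPBA with NaHCO3 in CH2Cl2 at 0 °C should epoxidise only the electron-rich C10=C11 alkene and give 28 together with its (10S)-epimer F6, to be separated by preparative HPLC.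

**Further compounds**

F1 | step 11 | (S)-2-[3-(tert-butyldimethylsilyloxy)-6-methylhepta-1,5-dien-2-yl]-4,4,5,5-tetramethyl-1,3,2-dioxaborolane | C=C(B1OC(C)(C)C(C)(C)O1)[C@H](CC=C(C)C)O[Si](C)(C)C(C)(C)C
F2 | step 11 | conjugate adduct ketone: C2 hydroxyl, C3–C4 oxirane, C6 unsubstituted, C8 TBS ether | C=C([C@@H]1[C@H](O)[C@@H]2O[C@]2(C)C(=O)C1)[C@H](CC=C(C)C)O[Si](C)(C)C(C)(C)C
F3 | step 4 | racemic tricyclic hydroxy ketone from 4, C2 hydroxyl endo and anti to the oxirane | C[C@@]12O[C@H]2[C@H](O)[C@@H]2[C@@H]3C=C[C@@H](C3)[C@@H]2C1=O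
F4 | step 4 | racemic anti-epoxyquinol, C2 epimer of 6 | C1=C[C@@H](O)[C@@H]2O[C@]2(C)C1=O
F5 | step 4 | racemic 4-nitrobenzoate of 6 | C1=C[C@H](OC(=O)c3ccc(cc3)[N+](=O)[O-])[C@@H]2O[C@]2(C)C1=O
F6 | step 14 | (10S)-epimer of 28 | C=C([C@@H]1[C@H](OC(=O)/C(C)=C/C)[C@@H]2O[C@]2(C)C(=O)[C@H]1OC(C)=O)[C@H](C[C@@H]1OC1(C)C)OC(=O)/C(C)=C/C
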